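# Total synthesis proposal for CNP0275555.0 (C48H33ClO24)

## Analysis of the target

The target is an octameric chlorinated phlorotannin. Eight benzene rings are joined by five diaryl ether bridges and two biaryl bonds, and they carry nineteen free hydroxyl groups and one chlorine.

Ring labels follow the SMILES. The central ring C has C1 (O to ring B), C2 (H), C3 (OH), C4 (H), C5 (O to ring D) and C6 (O to ring E). Ring E is 4-chloro-3,5-dihydroxyphenyl, bound through E1.

Ring B has B1 (O to ring A, a 2,4,6-trihydroxyphenyl), B2 (H), B3 (OH), B4 (O to ring C), B5 (OH) and B6 (C–C bond to ring G, a 2,4,6-trihydroxyphenyl). Ring D with rings F and H repeats this pattern atom for atom. The molecule therefore has a local mirror plane through C3 and C6 of ring C.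

There is no stereocentre. The two biaryl axes (B6–G1 and its twin on ring D) are tetra-ortho-substituted, but rings G and H are symmetric about the axis, so nothing stereochemical has to be set.

The hard part is the contiguous C5–C6–C1 tris(aryloxy) array of ring C. Each bridge to ring B or D has three ortho substituents and joins two electron-rich rings, which is the worst case for aromatic C–O coupling.

Three sensitivities shape the route:
- The free polyphenol, and every 4-aryloxy-2,6-dioxygenated phenol on the way, is easily oxidised to a quinone with loss of a ring.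
- The C–Cl bond forbids hydrogenolysis.
- The many nucleophilic C–H positions make late electrophilic functionalisation unselective.

The feature exploited is this: C5–C6–C1 with its three oxygens is the skeleton of a 1,3-dioxygenated propan-2-one, and C2–C3–C4 is the skeleton of a 2-substituted malondialdehyde. Both are symmetric about the same plane as the target, so ring C can be built instead of bought.

## Retrosynthetic reasoning

**26 ⇒ 25.** The last operation only uncovers oxygen: eighteen O–CH3 bonds of 25 are cut. Methyl ethers are chosen because every ring can then be bought in methylated form, and because the C–Cl bond of ring E rules out benzyl ethers and hydrogenolysis. The forward reaction must cleave alkyl–oxygen bonds and leave the five aryl–O–aryl bridges, the two biaryl bonds and the chloride alone.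

**25 ⇒ 24 ⇒ 23 ⇒ 22.** The C3–O bond of ring C is traced back to a C3–N bond, through diazonium salt 24 and aniline 23 to nitroarene 22. The nitro group is accepted at C3 because it is what makes the ring synthesis below work. Its price is two reliable functional group steps.

**22 ⇒ 16 + 21.** Of the two C–O bonds of the C6–O–E1 bridge, the one to E1 is cut. E1 has two hydrogen neighbours, while C6 is flanked by two large aryloxy groups. Ring C supplies the oxygen as the phenolate of 16, and ring E comes as the aryl cation equivalent 21. The forward reaction must transfer only the chlorinated aryl group of 21.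

**16 ⇒ 13 + 14 (key disconnection).** The C1–C2 and C4–C5 bonds of ring C are cut, which opens the ring into two symmetric three-carbon pieces.
- Ketone 13 supplies C5–C6–C1 with both arms already on oxygen.
- Dialdehyde salt 14 supplies C2–C3–C4 with nitrogen at C3.

What is gained is that no C–O bond ever has to be made at the aromatic carbons C1 and C5, and the 1,2,3,5 pattern follows from connectivity alone. The forward reaction must perform two aldol condensations and aromatise.

**13 ⇒ 10 + 11 (through 12).** The two O–CH2 bonds are cut. The most hindered ether bonds of the target thereby become substitutions at the sp3 carbons of 11, where the two ortho-methoxy groups of phenol 10 hardly matter. One step leads to the precursor of the key step.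

**10 ⇒ 9 ⇒ 8.** The B4–OH is traced back to a formyl group. The formyl group stands para to B1, and this is the reason for choosing it, since it activates B1 in the disconnection after next.

**8 ⇒ 4 + 5 (through 6 and 7).** The B6–G1 biaryl bond is cut. Ring G comes from 5 by metalation, and ring B carries bromine at B6. The handle must already be in place, because a halogenation after ring A has arrived would attack ring A.

**4 ⇒ 2 + 3, and 2 ⇒ 1.** The B1–O bond is cut on the side of ring B, where the para formyl group allows an addition–elimination with phenol 3. The B6 bromine goes back to 1, in which all directing effects point at that carbon.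

**21 ⇒ 19 + 5 (through 20), and 19 ⇒ 17 (through 18).** The iodonium salt is cut at the bond from iodine to the trimethoxyphenyl spectator. The iodine of 19 stands at the one position of 17 that electrophiles avoid and that a sterically governed C–H borylation finds.

## Alternatives that were turned down

**Alternative 1:** The textbook route cuts the aromatic C1–O and C5–O bonds of a purchased ring C. The forward key step is a twofold copper-catalysed Ullmann coupling of phenol 10 with 1,3-dibromo-2-(4-chloro-3,5-dimethoxyphenoxy)-5-methoxybenzene A1, which gives the nonadecamethyl ether A2.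
- Each new ether has three ortho substituents, and both bromides lie next to the ring E oxygen.
- A1 carries three donors and is a poor electrophile.
- Phenol 10 is a hindered nucleophile that hot basic copper would oxidise.
- The second coupling must succeed beside the first. Hydrodebromination would give products that differ from A2 by one arm only.
- A1 itself needs several steps, because its substitution pattern is not the one that electrophilic bromination delivers.

The whole risk falls on the most valuable intermediate, with no structural help.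

**Alternative 2:** Here ring C serves as a quinone dielectrophile. The forward key step is a twofold addition–elimination of phenol 10 on 2,6-dichloro-1,4-benzoquinone A3 to give 2,6-bis(ArO)-1,4-benzoquinone A4. Reduction and arylation of the hindered hydroxyl group would follow.
- The oxygen pattern maps well, but the redox pairing does not. Phenol 10 is a 4-aryloxy-2,6-dimethoxyphenol, and A3 is a strong enough oxidant to take electrons from its phenolate. Ring B would then collapse to a quinone and expel 3.
- The unsubstituted carbons of A3 are competing sites of attack.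
- After reduction, the two hydroxyl groups of ring C would still have to be told apart, which costs the step that the quinone seemed to save.

**Alternative 3:** The two biaryl bonds are cut last. The forward key step is a twofold anodic dehydrogenative cross-coupling of the hexameric permethyl ether A5 (the skeleton without rings G and H) with arene 5, giving A2.
- The idea is attractive because B2 and B6 are equivalent in A5, so either position gives the same product.
- The anode would first oxidise the most electron-rich rings, which are A and F and arene 5 itself, not B and D.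
- A5 offers twelve nucleophilic C–H positions, and nothing stops a second arylation at B2.
- The bonds to be formed are tetra-ortho-substituted.

Site selectivity cannot be argued from the structure.

Key step: step 6

Remark: the SMILES of the target holds no stereodescriptor and the structure has no stereogenic element, so only the open-chain intermediate 15 carries a double-bond descriptor. Compounds 1, 3, 5, 11, 14 and 17 are taken as catalogue chemicals.

Abbreviation: ArO– is the aryloxy residue of phenol 10, that is 2,6-dimethoxy-3-(2,4,6-trimethoxyphenyl)-4-(2,4,6-trimethoxyphenoxy)phenoxy.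

## Route

**Step 1**
Reactants: 1 4-fluoro-2,6-dimethoxybenzaldehyde
Product: 2 3-bromo-4-fluoro-2,6-dimethoxybenzaldehyde
Conditions: NBS (1.0 equiv), MeCN, 0 °C to rt
Reagents that add atoms: N-bromosuccinimide, O=C1CCC(=O)N1Br
Why: Electrophilic aromatic bromination; C3 is ortho to one methoxy group, para to the other, ortho to fluorine and meta to the formyl group, so all directing effects meet at the two equivalent positions C3 and C5, and the first bromine deactivates the ring towards a second one.

**Step 2**
Reactants: 2 3-bromo-4-fluoro-2,6-dimethoxybenzaldehyde; 3 2,4,6-trimethoxyphenol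
Product: 4 3-bromo-2,6-dimethoxy-4-(2,4,6-trimethoxyphenoxy)benzaldehyde
Conditions: K2CO3, DMF, 90 °C, N2
Reagents that add atoms: none
Why: Nucleophilic aromatic substitution by addition–elimination; fluoride para to the formyl group and next to the inductively withdrawing bromine is the only good leaving group at an activated carbon, while bromide sits meta to the formyl group and stays. Exclusion of air protects the electron-rich phenolate of 3.

**Step 3**
Reactants: 4 3-bromo-2,6-dimethoxy-4-(2,4,6-trimethoxyphenoxy)benzaldehyde; 5 1,3,5-trimethoxybenzene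
Product: 8 2,6-dimethoxy-3-(2,4,6-trimethoxyphenyl)-4-(2,4,6-trimethoxyphenoxy)benzaldehyde, via 2,4,6-trimethoxyphenyllithium 6 (not isolated), via (2,4,6-trimethoxyphenyl)zinc chloride 7 (not isolated)
Conditions: 5 (1.5 equiv), n-BuLi, THF, 0 °C to rt; ZnCl2 (1.6 equiv), 0 °C to rt; then 4, Pd2(dba)3 (2 mol %), RuPhos (8 mol %), THF, 65 °C
Reagents that add atoms: n-butyllithium, [Li]CCCC (lithium in 6 only); zinc chloride, Cl[Zn]Cl (zinc and chlorine in 7 only)
Why: Ortho-lithiation of 5 between two methoxy groups, transmetalation and Negishi coupling; bulky dialkylbiarylphosphine ligands on zerovalent palladium are established for tetra-ortho-substituted biaryls, all four ortho groups are oxygen-linked and therefore small at the reacting carbon, and the arylzinc halide neither protodemetalates like the boronic acid nor adds to the hindered, electron-rich aldehyde. The new axis is not stereogenic because ring G is symmetric about it.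

**Step 4**
Reactants: 8 2,6-dimethoxy-3-(2,4,6-trimethoxyphenyl)-4-(2,4,6-trimethoxyphenoxy)benzaldehyde
Product: 10 2,6-dimethoxy-3-(2,4,6-trimethoxyphenyl)-4-(2,4,6-trimethoxyphenoxy)phenol (ArOH), via aryl formate 9 (not isolated)
Conditions: mCPBA (1.2 equiv), CH2Cl2, 0 °C to rt; aq. Na2S2O3 wash; then K2CO3 (0.2 equiv), degassed MeOH, 0 °C, N2
Reagents that add atoms: 3-chloroperoxybenzoic acid, OOC(=O)c1cccc(Cl)c1
Why: Baeyer–Villiger oxidation of Dakin type; two ortho-methoxy groups and the para-aryloxy group make aryl migration fast. The oxidation-prone phenol stays masked as formate 9 until the oxidant has been destroyed, and methanolysis then releases 10.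

**Step 5**
Reactants: 10 ArOH (2.05 equiv); 11 1,3-dichloropropan-2-one
Product: 13 1,3-bis(ArO)propan-2-one, via monoalkylated chloroketone 12 (not isolated)
Conditions: K2CO3, MeCN, 50 °C, N2
Reagents that add atoms: none
Why: Twofold Williamson ether synthesis; SN2 displacement at the primary carbon of an α-chloroketone is very fast and almost blind to the two ortho-methoxy groups of the phenolate, so the bonds that become the most hindered diaryl ethers of the target form under mild conditions.

**Step 6**
Reactants: 13 1,3-bis(ArO)propan-2-one; 14 sodium nitromalonaldehyde monohydrate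
Product: 16 2,6-bis(ArO)-4-nitrophenol, via open-chain nitronate 15 (not isolated)
Conditions: 14 (1.5 equiv), NaOH (2 equiv), THF–EtOH–H2O, 0 °C to rt, N2; then 1 M HCl
Reagents that add atoms: none
Why: Hydroxide converts 13 into its enolate, whose carbon (the future C1) adds to one formyl group of 14, and loss of water gives the open-chain nitronate 15 (first aldol condensation, C1–C2 bond). The charge of 15 is spread over the nitro-substituted dienolate, so rotation about C1–C2 and C2–C3 is easy and the geometry needed for closure is always within reach. The second α-carbon (C5) then adds to the remaining formyl carbon C4 in a 6-(enolendo)-exo-trig aldol closure of ring C, and loss of a second water with tautomerisation gives the aromatic 4-nitrophenolate, a thermodynamic sink that makes the sequence irreversible. The closest known reaction type is the classical condensation of sodium nitromalonaldehyde with ketones bearing two α-methylene groups, which gives 2,6-disubstituted 4-nitrophenols. No stereocentre is formed. Regiochemistry needs no control, because the carbonyl carbon must become C6, the two symmetry-equivalent α-carbons with their aryloxy groups must become C1 and C5, and the nitro carbon must end up para at C3. The selectivity required is cross-condensation over self-aldolisation of 13; it is secured by the excess of the non-enolisable dialdehyde 14, whose nitro group draws the negative charge away from the formyl carbons and keeps them electrophilic, and by the steric shielding of the carbonyl group of 13.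

**Step 7**
Reactants: 17 2-chloro-1,3-dimethoxybenzene
Product: 19 2-chloro-5-iodo-1,3-dimethoxybenzene, via pinacol boronate 18 (not isolated)
Conditions: [Ir(OMe)(cod)]2 (1.5 mol %), dtbpy (3 mol %), B2pin2 (1.0 equiv), THF, 80 °C; evaporate; then CuI (10 mol %), 1,10-phenanthroline (20 mol %), KI (1.5 equiv), MeOH–H2O, air, 80 °C
Reagents that add atoms: bis(pinacolato)diboron, CC1(C)OB(OC1(C)C)B1OC(C)(C)C(C)(C)O1 (boron and pinacol in 18 only); potassium iodide, [K+].[I-]
Why: Iridium-catalysed C–H borylation is governed by sterics, and C5–H is the only C–H bond of 17 without an ortho substituent; copper-catalysed aerobic iododeboronation then exchanges boron for iodine at the same carbon. Electrophilic iodination would give the wrong isomer.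

**Step 8**
Reactants: 19 2-chloro-5-iodo-1,3-dimethoxybenzene; 5 1,3,5-trimethoxybenzene
Product: 21 (4-chloro-3,5-dimethoxyphenyl)(2,4,6-trimethoxyphenyl)iodonium tosylate, via hydroxy(tosyloxy)iodoarene 20 (not isolated)
Conditions: mCPBA (1.0 equiv), TsOH·H2O (1.0 equiv), MeCN, 77 °C; then 5 (1.0 equiv), 77 °C; precipitation from Et2O
Reagents that add atoms: 4-methylbenzenesulfonic acid monohydrate, Cc1ccc(S(=O)(=O)O)cc1.O; 3-chloroperoxybenzoic acid, OOC(=O)c1cccc(Cl)c1 (oxygen of the hydroxyl group in 20 only)
Why: One-pot oxidation of an aryl iodide to trivalent iodine followed by electrophilic substitution on the very nucleophilic arene 5, the standard entry to unsymmetrical diaryliodonium salts. The ring of 19 is protected from self-arylation by chlorine, by iodine and by the crowding of its two open positions.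

**Step 9**
Reactants: 16 2,6-bis(ArO)-4-nitrophenol; 21 (4-chloro-3,5-dimethoxyphenyl)(2,4,6-trimethoxyphenyl)iodonium tosylate
Product: 22 1,3-bis(ArO)-2-(4-chloro-3,5-dimethoxyphenoxy)-5-nitrobenzene
Conditions: 21 (1.3 equiv), K2CO3, MeCN, 60 °C
Reagents that add atoms: none
Why: Metal-free O-arylation of a phenol with a diaryliodonium salt, by ligand exchange at trivalent iodine and then ligand coupling, a method known to tolerate both 2,6-disubstituted and nitro-substituted phenols. The electron-rich trimethoxyphenyl group is the spectator, and the transferred aryl group has no ortho substituent, so the hindered phenolate meets an open ipso carbon.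

**Step 10**
Reactants: 22 1,3-bis(ArO)-2-(4-chloro-3,5-dimethoxyphenoxy)-5-nitrobenzene
Product: 23 3,5-bis(ArO)-4-(4-chloro-3,5-dimethoxyphenoxy)aniline
Conditions: H2 (1 atm), sulfided Pt/C, THF–EtOH, rt
Reagents that add atoms: none
Why: Chemoselective catalytic hydrogenation of a nitroarene; sulfided platinum is the standard catalyst for halonitroarenes and leaves the hindered, electron-rich C–Cl bond intact. The molecule holds no other reducible group.

**Step 11**
Reactants: 23 3,5-bis(ArO)-4-(4-chloro-3,5-dimethoxyphenoxy)aniline
Product: 25 3,5-bis(ArO)-4-(4-chloro-3,5-dimethoxyphenoxy)phenol, via diazonium hydrogensulfate 24 (not isolated)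
Conditions: NaNO2 (1.0 equiv), aq. H2SO4, MeCN, 0 °C; then Cu(NO3)2 (excess), Cu2O (0.5 equiv), H2O, rt
Reagents that add atoms: sodium nitrite, [Na+].[O-]N=O (nitrogen in 24 only); sulfuric acid, OS(=O)(=O)O (counter-ion in 24 only); water, O
Why: Diazotisation and copper-mediated hydroxydediazoniation of Sandmeyer type; monovalent copper reduces 24 to the aryl radical and hydrated divalent copper delivers the hydroxyl group at room temperature, so hot acid is avoided. The radical at C3 has only hydrogen neighbours, so no Pschorr-type closure onto another ring is possible.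

**Step 12**
Reactants: 25 3,5-bis(ArO)-4-(4-chloro-3,5-dimethoxyphenoxy)phenol
Product: 26 CNP0275555.0
Conditions: BBr3 (40 equiv), CH2Cl2, −78 °C to rt, Ar; then H2O, 0 °C; Sephadex LH-20, degassed MeOH
Reagents that add atoms: none
Why: Lewis-acid ether cleavage; bromide attacks only the methyl carbon of each boron-complexed ether (SN2), so all eighteen O–CH3 bonds fall while the diaryl ether bridges, the biaryl bonds and the aryl chloride, which offer no sp3 carbon, are left alone.

## Compound list

1 | 4-fluoro-2,6-dimethoxybenzaldehyde | COc1cc(F)cc(OC)c1C=O | starting material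
2 | 3-bromo-4-fluoro-2,6-dimethoxybenzaldehyde | O=Cc1c(OC)cc(F)c(Br)c1OC | intermediate
3 | 2,4,6-trimethoxyphenol | COc1cc(OC)c(O)c(OC)c1 | starting material
4 | 3-bromo-2,6-dimethoxy-4-(2,4,6-trimethoxyphenoxy)benzaldehyde | O=Cc1c(OC)cc(Oc2c(OC)cc(OC)cc2OC)c(Br)c1OC | intermediate
5 | 1,3,5-trimethoxybenzene | COc1cc(OC)cc(OC)c1 | starting material
6 | 2,4,6-trimethoxyphenyllithium | [Li]c1c(OC)cc(OC)cc1OC | intermediate
7 | (2,4,6-trimethoxyphenyl)zinc chloride | Cl[Zn]c1c(OC)cc(OC)cc1OC | intermediate
8 | 2,6-dimethoxy-3-(2,4,6-trimethoxyphenyl)-4-(2,4,6-trimethoxyphenoxy)benzaldehyde | O=Cc1c(OC)cc(Oc2c(OC)cc(OC)cc2OC)c(-c2c(OC)cc(OC)cc2OC)c1OC | intermediate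
9 | 2,6-dimethoxy-3-(2,4,6-trimethoxyphenyl)-4-(2,4,6-trimethoxyphenoxy)phenyl formate | O=COc1c(OC)cc(Oc2c(OC)cc(OC)cc2OC)c(-c2c(OC)cc(OC)cc2OC)c1OC | intermediate
10 | 2,6-dimethoxy-3-(2,4,6-trimethoxyphenyl)-4-(2,4,6-trimethoxyphenoxy)phenol (ArOH) | Oc1c(OC)cc(Oc2c(OC)cc(OC)cc2OC)c(-c2c(OC)cc(OC)cc2OC)c1OC | intermediate
11 | 1,3-dichloropropan-2-one | ClCC(=O)CCl | starting material
12 | 1-chloro-3-(ArO)propan-2-one | ClCC(=O)COc1c(OC)cc(Oc2c(OC)cc(OC)cc2OC)c(-c2c(OC)cc(OC)cc2OC)c1OC | intermediate
13 | 1,3-bis(ArO)propan-2-one | O=C(COc1c(OC)cc(Oc2c(OC)cc(OC)cc2OC)c(-c2c(OC)cc(OC)cc2OC)c1OC)COc1c(OC)cc(Oc2c(OC)cc(OC)cc2OC)c(-c2c(OC)cc(OC)cc2OC)c1OC | intermediate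
14 | sodium nitromalonaldehyde monohydrate (drawn as the nitronate) | O=CC(C=O)=[N+]([O-])[O-].[Na+].O | starting material
15 | sodium nitronate of (E)-4,6-bis(ArO)-2-nitro-5-oxohex-3-enal (configurationally labile, drawn in the geometry that closes) | [Na+].O=CC(=[N+]([O-])[O-])/C=C(/Oc1c(OC)cc(Oc2c(OC)cc(OC)cc2OC)c(-c2c(OC)cc(OC)cc2OC)c1OC)C(=O)COc1c(OC)cc(Oc2c(OC)cc(OC)cc2OC)c(-c2c(OC)cc(OC)cc2OC)c1OC | intermediate
16 | 2,6-bis(ArO)-4-nitrophenol | Oc3c(Oc1c(OC)cc(Oc2c(OC)cc(OC)cc2OC)c(-c2c(OC)cc(OC)cc2OC)c1OC)cc([N+](=O)[O-])cc3Oc1c(OC)cc(Oc2c(OC)cc(OC)cc2OC)c(-c2c(OC)cc(OC)cc2OC)c1OC | intermediate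
17 | 2-chloro-1,3-dimethoxybenzene | COc1cccc(OC)c1Cl | starting material
18 | 2-(4-chloro-3,5-dimethoxyphenyl)-4,4,5,5-tetramethyl-1,3,2-dioxaborolane | COc1cc(B2OC(C)(C)C(C)(C)O2)cc(OC)c1Cl | intermediate
19 | 2-chloro-5-iodo-1,3-dimethoxybenzene | COc1cc(I)cc(OC)c1Cl | intermediate
20 | 2-chloro-5-[hydroxy(tosyloxy)iodo]-1,3-dimethoxybenzene | COc1cc(I(O)OS(=O)(=O)c2ccc(C)cc2)cc(OC)c1Cl | intermediate
21 | (4-chloro-3,5-dimethoxyphenyl)(2,4,6-trimethoxyphenyl)iodonium tosylate | COc1cc([I+]c2c(OC)cc(OC)cc2OC)cc(OC)c1Cl.Cc1ccc(S(=O)(=O)[O-])cc1 | intermediate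
22 | 1,3-bis(ArO)-2-(4-chloro-3,5-dimethoxyphenoxy)-5-nitrobenzene | O=[N+]([O-])c3cc(Oc1c(OC)cc(Oc2c(OC)cc(OC)cc2OC)c(-c2c(OC)cc(OC)cc2OC)c1OC)c(Oc1cc(OC)c(Cl)c(OC)c1)c(Oc1c(OC)cc(Oc2c(OC)cc(OC)cc2OC)c(-c2c(OC)cc(OC)cc2OC)c1OC)c3 | intermediate
23 | 3,5-bis(ArO)-4-(4-chloro-3,5-dimethoxyphenoxy)aniline | Nc3cc(Oc1c(OC)cc(Oc2c(OC)cc(OC)cc2OC)c(-c2c(OC)cc(OC)cc2OC)c1OC)c(Oc1cc(OC)c(Cl)c(OC)c1)c(Oc1c(OC)cc(Oc2c(OC)cc(OC)cc2OC)c(-c2c(OC)cc(OC)cc2OC)c1OC)c3 | intermediate
24 | 3,5-bis(ArO)-4-(4-chloro-3,5-dimethoxyphenoxy)benzenediazonium hydrogensulfate | N#[N+]c3cc(Oc1c(OC)cc(Oc2c(OC)cc(OC)cc2OC)c(-c2c(OC)cc(OC)cc2OC)c1OC)c(Oc1cc(OC)c(Cl)c(OC)c1)c(Oc1c(OC)cc(Oc2c(OC)cc(OC)cc2OC)c(-c2c(OC)cc(OC)cc2OC)c1OC)c3.OS(=O)(=O)[O-] | intermediate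
25 | 3,5-bis(ArO)-4-(4-chloro-3,5-dimethoxyphenoxy)phenol | Oc3cc(Oc1c(OC)cc(Oc2c(OC)cc(OC)cc2OC)c(-c2c(OC)cc(OC)cc2OC)c1OC)c(Oc1cc(OC)c(Cl)c(OC)c1)c(Oc1c(OC)cc(Oc2c(OC)cc(OC)cc2OC)c(-c2c(OC)cc(OC)cc2OC)c1OC)c3 | intermediate
26 | CNP0275555.0 | Oc1cc(O)c(Oc2cc(O)c(Oc3cc(O)cc(Oc4c(O)cc(Oc5c(O)cc(O)cc5O)c(-c5c(O)cc(O)cc5O)c4O)c3Oc3cc(O)c(Cl)c(O)c3)c(O)c2-c2c(O)cc(O)cc2O)c(O)c1 | target

## Step count and risk

Total step count: 12. Longest linear sequence: 10 (steps 1 to 6 and 9 to 12). Steps 7 and 8 form a side branch of two steps.

**Step 6 (key step).** Three things are most likely to go wrong: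
- a slow first addition, because the α-carbons of 13 sit next to very large aryloxy groups and 13 dissolves poorly in aqueous base;
- base-induced deformylation of 14 or self-aldolisation of 13, which could then outrun the cross-condensation;
- stalling at the open-chain stage.

The fallback gives up the ring construction and uses aromatic C–O coupling on an acceptor-substituted ring. It sets out from 10 and 21 and comes back at 22. Purchased 2,6-dibromo-4-nitrophenol F1 is O-arylated with 21 (K2CO3, MeCN, 60 °C) to give 1,3-dibromo-2-(4-chloro-3,5-dimethoxyphenoxy)-5-nitrobenzene F2. A twofold Ullmann coupling of F2 with 10 (CuI, picolinic acid, K3PO4, DMSO, 100 °C) gives 22. The nitro group lowers the electron density of the dibromide compared with the electrophile of the textbook route.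

**Step 9.** The weakly nucleophilic, doubly flanked nitrophenolate may bind poorly to iodine. Thermal decay of the iodonium salt or transfer of tosylate could then compete with ligand coupling.

The fallback reverses the polarity of the bridge and uses the para-nitro group as activator. It sets out from 16 and 18 and comes back at 22.
- SO2F2 and Et3N convert 16 into 2,6-bis(ArO)-4-nitrophenyl fluorosulfate F3.
- NMe4F in DMF turns F3 into 1,3-bis(ArO)-2-fluoro-5-nitrobenzene F4.
- Boronate 18 is oxidised with NaBO3 to 4-chloro-3,5-dimethoxyphenol F5.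
- The small phenolate of F5 displaces fluoride from F4 (K2CO3, DMF, 80 °C) to give 22.

**Step 3.** Oxidative addition and reductive elimination at a bromide flanked by a methoxy and a large aryloxy group may be slow. Hydrodebromination and homocoupling of the zinc reagent would then take over.

The fallback changes the order of bond formation, so that the coupling meets only fluorine and methoxy as neighbours. It sets out from 2 and comes back at 8. Negishi coupling of 2 with 7 gives 4-fluoro-2,6-dimethoxy-3-(2,4,6-trimethoxyphenyl)benzaldehyde F6. Addition–elimination with 3 (Cs2CO3, DMSO, 120 °C) then gives 8.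

**Step 5.** The chloroketone may be lost to base-induced self-condensation, to attack at the carbonyl group with epoxide formation, or to Favorskii-type paths. The reaction may also stop after the first substitution.

The fallback forms the two ether bonds at the alcohol oxidation level. It sets out from 10 and comes back at 13. Two equivalents of 10 are alkylated with racemic epichlorohydrin F7 (K2CO3, DMF, 80 °C) to give 1,3-bis(ArO)propan-2-ol F8. Dess–Martin periodinane in CH2Cl2 oxidises F8 to 13.

**Step 11.** C-nitrosation or azo coupling at the electron-rich trimethoxyphenyl rings may occur. Hydrogen abstraction by the aryl radical (hydrodediazoniation) may also erode the conversion.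

The fallback forms a C–B bond in a non-aqueous, acid-free medium and oxidises it afterwards. It sets out from 23 and comes back at 25. Treatment of 23 with t-BuONO and B2pin2 in MeCN at rt (Sandmeyer-type borylation) gives 2-[3,5-bis(ArO)-4-(4-chloro-3,5-dimethoxyphenoxy)phenyl]-4,4,5,5-tetramethyl-1,3,2-dioxaborolane F9. NaBO3 in THF–H2O then converts F9 into 25.

**Step 12.** Three failure modes are foreseen:
- Partly cleaved borates may precipitate and stop the cleavage short of eighteen methyl groups.
- Acid may promote dehydrative closure between ortho hydroxyl groups across a biaryl axis.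
- The free polyphenol may oxidise in air during isolation.

The fallback isolates a stable derivative instead of the polyphenol. It sets out from 25 and comes back at 26. The crude product of the BBr3 cleavage is acetylated in the same flask (Ac2O, pyridine) to the nonadecaacetate of the target F10, which can be chromatographed on silica. Incompletely cleaved material can be recognised and resubmitted at this point. Catalytic K2CO3 in degassed MeOH under argon then releases 26.

## Further compounds

F1 | step 6 | 2,6-dibromo-4-nitrophenol (purchased) | Oc1c(Br)cc([N+](=O)[O-])cc1Br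
F2 | step 6 | 1,3-dibromo-2-(4-chloro-3,5-dimethoxyphenoxy)-5-nitrobenzene | O=[N+]([O-])c1cc(Br)c(Oc2cc(OC)c(Cl)c(OC)c2)c(Br)c1
F3 | step 9 | 2,6-bis(ArO)-4-nitrophenyl fluorosulfate | O=S(=O)(F)Oc3c(Oc1c(OC)cc(Oc2c(OC)cc(OC)cc2OC)c(-c2c(OC)cc(OC)cc2OC)c1OC)cc([N+](=O)[O-])cc3Oc1c(OC)cc(Oc2c(OC)cc(OC)cc2OC)c(-c2c(OC)cc(OC)cc2OC)c1OC
F4 | step 9 | 1,3-bis(ArO)-2-fluoro-5-nitrobenzene | Fc3c(Oc1c(OC)cc(Oc2c(OC)cc(OC)cc2OC)c(-c2c(OC)cc(OC)cc2OC)c1OC)cc([N+](=O)[O-])cc3Oc1c(OC)cc(Oc2c(OC)cc(OC)cc2OC)c(-c2c(OC)cc(OC)cc2OC)c1OC
F5 | step 9 | 4-chloro-3,5-dimethoxyphenol | COc1cc(O)cc(OC)c1Cl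
F6 | step 3 | 4-fluoro-2,6-dimethoxy-3-(2,4,6-trimethoxyphenyl)benzaldehyde | O=Cc1c(OC)cc(F)c(-c2c(OC)cc(OC)cc2OC)c1OC
F7 | step 5 | epichlorohydrin, racemic (purchased) | ClCC1CO1
F8 | step 5 | 1,3-bis(ArO)propan-2-ol | OC(COc1c(OC)cc(Oc2c(OC)cc(OC)cc2OC)c(-c2c(OC)cc(OC)cc2OC)c1OC)COc1c(OC)cc(Oc2c(OC)cc(OC)cc2OC)c(-c2c(OC)cc(OC)cc2OC)c1OC
F9 | step 11 | 2-[3,5-bis(ArO)-4-(4-chloro-3,5-dimethoxyphenoxy)phenyl]-4,4,5,5-tetramethyl-1,3,2-dioxaborolane | CC1(C)OB(OC1(C)C)c3cc(Oc1c(OC)cc(Oc2c(OC)cc(OC)cc2OC)c(-c2c(OC)cc(OC)cc2OC)c1OC)c(Oc1cc(OC)c(Cl)c(OC)c1)c(Oc1c(OC)cc(Oc2c(OC)cc(OC)cc2OC)c(-c2c(OC)cc(OC)cc2OC)c1OC)c3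
F10 | step 12 | nonadecaacetate of the target | CC(=O)Oc3cc(Oc1c(OC(C)=O)cc(Oc2c(OC(C)=O)cc(OC(C)=O)cc2OC(C)=O)c(-c2c(OC(C)=O)cc(OC(C)=O)cc2OC(C)=O)c1OC(C)=O)c(Oc1cc(OC(C)=O)c(Cl)c(OC(C)=O)c1)c(Oc1c(OC(C)=O)cc(Oc2c(OC(C)=O)cc(OC(C)=O)cc2OC(C)=O)c(-c2c(OC(C)=O)cc(OC(C)=O)cc2OC(C)=O)c1OC(C)=O)c3
A1 | alternative 1 | 1,3-dibromo-2-(4-chloro-3,5-dimethoxyphenoxy)-5-methoxybenzene | COc1cc(Br)c(Oc2cc(OC)c(Cl)c(OC)c2)c(Br)c1
A2 | alternative 1 | nonadecamethyl ether of the target (methyl ether of 25) | COc3cc(Oc1c(OC)cc(Oc2c(OC)cc(OC)cc2OC)c(-c2c(OC)cc(OC)cc2OC)c1OC)c(Oc1cc(OC)c(Cl)c(OC)c1)c(Oc1c(OC)cc(Oc2c(OC)cc(OC)cc2OC)c(-c2c(OC)cc(OC)cc2OC)c1OC)c3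
A3 | alternative 2 | 2,6-dichloro-1,4-benzoquinone | O=C1C(Cl)=CC(=O)C=C1Cl
A4 | alternative 2 | 2,6-bis(ArO)-1,4-benzoquinone | O=C3C(Oc1c(OC)cc(Oc2c(OC)cc(OC)cc2OC)c(-c2c(OC)cc(OC)cc2OC)c1OC)=CC(=O)C=C3Oc1c(OC)cc(Oc2c(OC)cc(OC)cc2OC)c(-c2c(OC)cc(OC)cc2OC)c1OC
A5 | alternative 3 | 2-(4-chloro-3,5-dimethoxyphenoxy)-1,3-bis[2,6-dimethoxy-4-(2,4,6-trimethoxyphenoxy)phenoxy]-5-methoxybenzene | COc3cc(Oc1c(OC)cc(Oc2c(OC)cc(OC)cc2OC)cc1OC)c(Oc1cc(OC)c(Cl)c(OC)c1)c(Oc1c(OC)cc(Oc2c(OC)cc(OC)cc2OC)cc1OC)c3
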